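By 20.0 min the alpha run, which is the flask asked about, shows its highest reading of complex with two exchanged, 13.6%, higher than the rows on either side.

| setting | alpha | eta | flask |
|---|---|---|---|
| starting complex | 1 M | 1 M | 1.0 M |
| leaving ligand | 0.50 M | 0.25 M | 0.500 M |
| gas | 88 mM (held) | 88 mM (held) | 88 mM (held) |
| remark | the very flask that is asked about, followed so far | run made earlier |  |
| time |  |  | 4.0 h |

| alpha: time / min | alpha: complex with two exchanged / % | eta: time / h | eta: complex with two exchanged / % |
|---|---|---|---|
| 3.00 | 6.0 | 0.0500 | 7.4 |
| 8.00 | 12.6 | 0.133 | 15.2 |
| 20.0 | 13.6 | 0.417 | 16.1 |
| 50.0 | 11.6 | 1.00 | 13.9 |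
| 120 | 10.7 | 3.00 | 12.6 |

(each reading ± 0.5 percentage points)

1. time up to 4.0 h at which complex with two exchanged stands highest
2. the amount of complex with two exchanged, in percent of the starting complex charged, at that time
3. the first time at which complex with two exchanged reaches 9.2%, in the same percent

- the numbers in the tables scatter with a standard deviation of 0.5 percentage points
- at the start none of the gas is in solution

The first two rows of the tables stand at equal times, and eta holds half the [leaving ligand] of alpha. Summed over these rows, eta stands 1.22 times over alpha. This is the halving factor, the gain in complex with two exchanged, as read from these rows, at equal time when [leaving ligand] is halved from the alpha charge, with starting complex and gas held.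

The third row of eta, 16.1% at 0.417 h, divided by this factor reads 13.2% on the scale of alpha. Beside the alpha readings of 12.6% at 8.00 min and 13.6% at 20.0 min, this reckoning puts a flat top between 8.00 min and 0.417 h, with heights that span 1 percentage point, against a scatter of 0.5 points in each reading.

The forecast, “I read its curve directly and use eta only as a check”, gives 14% at 0.24 h, a little above these readings, and 9.2% at 0.08 h.

The flask gives 13.2% at 0.216 h and reaches 9.2% at 0.0744 h, each within the tolerance of the forecast.

    starting complex + incoming ligand ⇌ leaving ligand + complex with one exchanged (K = 9.11, k = 3.16 /M/min)
    gas ⇌ incoming ligand, rate k2*(csat - [incoming ligand]) (kL = 12.0 /min)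
    incoming ligand ⇌ dormant form (K = 10.8, k = 0.0591 /min)
    complex with two exchanged + incoming ligand ⇌ leaving ligand + complex with three exchanged (K = 11.0, k = 0.127 /M/min)
    complex with one exchanged + incoming ligand ⇌ leaving ligand + complex with two exchanged (K = 5.10, k = 1.87 /M/min)

In the flask the forward half-life of starting complex by the first exchange alone is 2.5 min at 0.177 h, shorter than the best time, and 99% of that step's turnover up to 4.0 h is done by 0.400 h. In the flask complex with three exchanged comes later, from 1.26% at the best time to 8.18% at 4.00 h, while complex with two exchanged eases from 13.2% to 10.9%.

A neighbour charged with 0.12 M of leaving ligand lies 2.06 halvings below the flask, so the factor, counted over these halvings, reckons 13.2% up to 19.7%. Its computed best is 17.9%, lower than that count.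

All runs are calculated on assumed constants; noise was put on by code.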